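1. Locants (pyrrolo[1,2-a]azepine core): N4, C5 (aminal CH of the fused butenolide), C6–C8, C9 (spiro carbon), C9a, C1–C3 (pyrrolidine); spirolactone C10–C12 (Me on C11); side-chain lactone C18 (OCH)–C21 (Me on C20). Enabling feature: C3 lies between the basic N4 and the carbinol carbon C18 of the side-chain lactone ring, so N4–C3 is a latent iminium bond (C3 at the aldehyde level) and C3–C18 a vinylogous Mannich bond to the γ-carbon of a 3-methylfuranone; the N4–C5–O aminal of the butenolide ring is configurationally mobile.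
2. Last disconnections: hydrogenation at C20; then the pyrrolidine ring (N4–C3, amine–aldehyde condensation) together with C3–C18 (vinylogous Mannich addition of 3-methyl-2-silyloxyfuran), from a tricyclic N-Boc aminal aldehyde.
3. Azepane ring: N4–C5 closure of the carbamate onto a γ-hydroxybutenolide (N-acyl-N,O-acetal); the butenolide is joined at C6–C7 by B-alkyl Suzuki–Miyaura coupling of a C9 vinyl group and then oxidised at C5.
4. Spirolactone: C9–C10 by chelation-controlled Grignard addition of a (2S)-3-silyloxy-2-methylpropyl unit to a vinyl ketone, then oxidative lactonisation; C9a, N4 and C1–C3 come from L-glutamic acid.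
5. Order of ring formation: spirolactone, azepane (the butenolide and the side-chain furanone enter as preformed rings), pyrrolidine last.

Key step: step 16

Assumption: the (5S) configuration of the N4–C5–O aminal is taken to be the thermodynamically preferred one, because this acyloxy-aminal can epimerise by reversible opening to the conjugated iminium carboxylate; C5 is therefore left to equilibrate at the end.

Step 1
Reactants: 1 N-Boc-L-glutamic acid 1-benzyl ester
Product: 2 benzyl (2S)-2-[(tert-butoxycarbonyl)amino]-5-hydroxypentanoate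
Conditions: BH3·SMe2, THF, 0 °C → rt; aq. NH4Cl
Reagents that add atoms: none
Why: Borane reduces the free carboxylic acid much faster than the benzyl ester or the carbamate (chemoselective borane reduction of a carboxylic acid), so only the side-chain acid becomes the primary alcohol and the C9a centre is untouched.

Step 2
Reactants: 2 benzyl (2S)-2-[(tert-butoxycarbonyl)amino]-5-hydroxypentanoate
Product: 3 benzyl (2S)-2-[(tert-butoxycarbonyl)amino]-5-[(tert-butyldiphenylsilyl)oxy]pentanoate
Conditions: TBDPSCl, imidazole, DMF, rt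
Reagents that add atoms: tert-butyl(chloro)diphenylsilane (TBDPSCl), CC(C)(C)[Si](Cl)(c1ccccc1)c1ccccc1
Why: Silyl ether formation at the primary alcohol, with the bulky TBDPS group chosen to survive the later Grignard, mild-acid and oxidation steps.

Step 3
Reactants: 3 benzyl (2S)-2-[(tert-butoxycarbonyl)amino]-5-[(tert-butyldiphenylsilyl)oxy]pentanoate
Product: 4 tert-butyl N-[(2S)-5-[(tert-butyldiphenylsilyl)oxy]-1-[methoxy(methyl)amino]-1-oxopentan-2-yl]carbamate (Weinreb amide)
Conditions: MeNH(OMe)·HCl, i-PrMgCl, THF, −20 → 0 °C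
Reagents that add atoms: N,O-dimethylhydroxylamine hydrochloride, CNOC.Cl
Why: Direct aminolysis of the ester by the chloromagnesium amide of N,O-dimethylhydroxylamine gives the Weinreb amide, and the N-magnesiated carbamate protects the α-centre from epimerisation.

Step 4
Reactants: 4 Weinreb amide; 5 vinylmagnesium bromide
Product: 6 tert-butyl N-[(4S)-7-[(tert-butyldiphenylsilyl)oxy]-3-oxohept-1-en-4-yl]carbamate (vinyl ketone)
Conditions: 5 (3 equiv), THF, −78 → 0 °C; inverse quench into cold 1 M HCl
Reagents that add atoms: none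
Why: Weinreb ketone synthesis, in which the magnesium chelate of the tetrahedral adduct prevents over-addition and collapses to the vinyl ketone only on the acidic inverse quench, which also keeps the liberated amine from adding to the enone.

Step 5
Reactants: 7 (2S)-3-bromo-2-methylpropan-1-ol
Product: 8 [(2S)-3-bromo-2-methylpropoxy](tert-butyl)dimethylsilane
Conditions: TBSCl, imidazole, CH2Cl2, rt
Reagents that add atoms: tert-butyl(chloro)dimethylsilane (TBSCl), CC(C)(C)[Si](C)(C)Cl
Why: Silyl ether formation protects the hydroxyl so that the bromide can be turned into a Grignard reagent that carries the C11 methyl centre.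

Step 6
Reactants: 6 vinyl ketone; 8 [(2S)-3-bromo-2-methylpropoxy](tert-butyl)dimethylsilane
Product: 10 tert-butyl N-[(4S,5R,7R)-8-[(tert-butyldimethylsilyl)oxy]-1-[(tert-butyldiphenylsilyl)oxy]-5-ethenyl-5-hydroxy-7-methyloctan-4-yl]carbamate, via Grignard reagent 9 (not isolated)
Conditions: 8, Mg, THF, rt (gives 9, 2.5 equiv); 6, THF, −78 °C; aq. NH4Cl
Reagents that add atoms: none
Why: Chelation-controlled Grignard 1,2-addition, in which the N-magnesiated carbamate and the ketone oxygen hold magnesium in a five-membered chelate, the alkyl group adds from the face of the C9a hydrogen (anti to the C1 chain) and so sets the C9 carbinol centre with the hydroxyl syn to nitrogen along the new C10–C9–C9a–C1 chain, while C11 comes unchanged from 8.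

Step 7
Reactants: 10 bis-silyl ether carbinol
Product: 11 tert-butyl N-[(4S,5R,7R)-1-[(tert-butyldiphenylsilyl)oxy]-5-ethenyl-5,8-dihydroxy-7-methyloctan-4-yl]carbamate
Conditions: PPTS (cat.), MeOH, rt
Reagents that add atoms: none
Why: Mild acid-catalysed methanolysis (selective desilylation) removes the primary TBS ether and leaves the more hindered TBDPS ether, the Boc group and the tertiary allylic alcohol intact.

Step 8
Reactants: 11 diol
Product: 13 tert-butyl N-[(1S)-4-[(tert-butyldiphenylsilyl)oxy]-1-[(2R,4R)-2-ethenyl-4-methyl-5-oxooxolan-2-yl]butyl]carbamate, via lactol 12 (not isolated)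
Conditions: TEMPO (cat.), PhI(OAc)2, CH2Cl2, rt
Reagents that add atoms: none
Why: Oxidative lactonisation of a 1,4-diol, in which TEMPO/PhI(OAc)2 oxidises the primary alcohol to the aldehyde, the tertiary hydroxyl traps it as the lactol and a second oxidation gives the γ-lactone without touching a stereocentre.

Step 9
Reactants: 14 3-methyltetronic acid
Product: 15 4-methyl-5-oxo-2,5-dihydrofuran-3-yl trifluoromethanesulfonate
Conditions: Tf2O, i-Pr2NEt, CH2Cl2, −78 °C
Reagents that add atoms: trifluoromethanesulfonic anhydride, O=S(=O)(OS(=O)(=O)C(F)(F)F)C(F)(F)F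
Why: O-Sulfonylation of the vinylogous acid (enol triflate formation) gives the electrophile for the cross-coupling.

Step 10
Reactants: 13 vinyl lactone; 15 butenolide triflate
Product: 17 tert-butyl N-[(1S)-4-[(tert-butyldiphenylsilyl)oxy]-1-[(2S,4R)-4-methyl-2-[2-(4-methyl-5-oxo-2,5-dihydrofuran-3-yl)ethyl]-5-oxooxolan-2-yl]butyl]carbamate, via alkylborane 16 (not isolated)
Conditions: 9-BBN, THF, rt; then 15, PdCl2(dppf) (cat.), AsPh3, K3PO4, DMF–H2O, rt
Reagents that add atoms: none
Why: Anti-Markovnikov hydroboration of the vinyl group followed by B-alkyl Suzuki–Miyaura coupling with the vinyl triflate forms the C7–C6 bond, and lactone, carbamate and silyl ether are inert to 9-BBN and to the mild base.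

Step 11
Reactants: 17 butenolide
Product: 19 tert-butyl N-[(1S)-4-[(tert-butyldiphenylsilyl)oxy]-1-[(2S,4R)-2-[2-(2-hydroxy-4-methyl-5-oxo-2,5-dihydrofuran-3-yl)ethyl]-4-methyl-5-oxooxolan-2-yl]butyl]carbamate (γ-hydroxybutenolide; lactol carbon both epimers), via silyloxyfuran 18 (not isolated)
Conditions: TIPSOTf, Et3N, CH2Cl2, 0 °C; then dimethyldioxirane, acetone, −78 °C; H2O work-up
Reagents that add atoms: dimethyldioxirane, CC1(C)OO1
Why: γ-Deprotonation and O-silylation give the aromatic 2-silyloxyfuran, which dimethyldioxirane oxidises at its free α-carbon (C5) so that aqueous work-up delivers the γ-hydroxybutenolide (oxidation of a 2-silyloxyfuran), while the saturated lactone is not enolised by Et3N.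

Step 12
Reactants: 19 γ-hydroxybutenolide
Product: 20 N4-Boc tricyclic aminal silyl ether (9S,9aS,11R; C5 both epimers)
Conditions: PPTS (cat.), 4 Å MS, PhMe, 80 °C
Reagents that add atoms: none
Why: Acid-catalysed N-acyl-N,O-acetal formation (amidoalkylation) between the carbamate N–H and the pseudo-acid lactol closes the seven-membered azepane ring with loss of water, helped by the quaternary C9 in the chain; both C5 epimers can form and both are carried on.

Step 13
Reactants: 20 N4-Boc tricyclic aminal silyl ether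
Product: 21 N4-Boc tricyclic aminal alcohol (C9a chain = 3-hydroxypropyl)
Conditions: HF·pyridine, pyridine, THF, 0 °C → rt
Reagents that add atoms: none
Why: Fluoride-mediated desilylation cleaves the TBDPS ether, and the pyridine-buffered medium leaves the N-Boc aminal and both lactones intact.

Step 14
Reactants: 21 N4-Boc tricyclic aminal alcohol
Product: 22 N4-Boc tricyclic aminal aldehyde (C3 = CHO)
Conditions: Dess–Martin periodinane, CH2Cl2, 0 °C → rt
Reagents that add atoms: none
Why: Dess–Martin oxidation stops at the aldehyde, which is stable here because N4 is fully substituted and cannot yet close onto C3.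

Step 15
Reactants: 23 3-methylfuran-2(5H)-one
Product: 24 triisopropyl[(3-methylfuran-2-yl)oxy]silane
Conditions: TIPSOTf, Et3N, CH2Cl2, 0 °C
Reagents that add atoms: triisopropylsilyl trifluoromethanesulfonate, CC(C)[Si](OS(=O)(=O)C(F)(F)F)(C(C)C)C(C)C
Why: γ-Deprotonation of the butenolide and O-silylation give the aromatic 2-silyloxyfuran (silyl dienol ether formation), the nucleophile that carries the complete side-chain lactone ring.

Step 16
Reactants: 22 N4-Boc tricyclic aminal aldehyde; 24 triisopropyl[(3-methylfuran-2-yl)oxy]silane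
Product: 27 19,20-didehydro target (side-chain 3-methylbutenolide; 3S,5S,9S,9aS,11R,18S), via ammonium aldehyde 25 (not isolated), via pyrrolinium ion 26 (not isolated)
Conditions: CF3CO2H, CH2Cl2, 0 °C → rt; concentrate (PhMe); 24, CH2Cl2, −78 → 0 °C; aq. NaHCO3; then MeOH, rt
Reagents that add atoms: none
Why: Acidolysis of the Boc group (loss of isobutene and CO2) frees N4–H of the aminal as the ammonium salt 25, which adds to the pendant C3 aldehyde in a 5-exo-trig closure and dehydrates to the endocyclic pyrrolinium ion 26, so that the pyrrolidine is closed as the last ring of the skeleton, and the 2-silyloxyfuran 24 then attacks C3 through its γ-carbon and loses the silyl group to give the butenolide 27. The closest known reaction type is the vinylogous Mannich addition of 2-silyloxyfurans to cyclic iminium and N-acyliminium ions, the standard way to build pyrrolidine–butenolide units. C3 is set by the C9a centre, because C9 with its spirolactone and the azepane ring shield one face of the planar iminium ion, so the furan adds anti to C9 and gives the 2,5-trans pyrrolidine; C18 is set by the open Mannich transition state, which in this reaction class favours the threo (3S,18S) pair. C5 is not fixed in 22, but in the tertiary amine 27 the N4 lone pair can expel the lactone carboxylate to a conjugated iminium carboxylate that recloses, so both C5 epimers should be funnelled to the more stable (5S) aminal on standing in methanol. The step needs site selectivity between two possible iminium carbons (C3 and C5), and this is secured because under acid N4 is either protonated or part of the C3 iminium ion and has no lone pair to ionise the C5–O bond, while C3 is unhindered and C5 is flanked by the tetrasubstituted alkene.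

Step 17
Reactants: 27 19,20-didehydro target
Product: 28 target CNP0155196.1 (3S,5S,9S,9aS,11R,18S,20S)
Conditions: H2 (1 atm), Rh/Al2O3 (cat.), EtOAc–AcOH, rt
Reagents that add atoms: none
Why: Heterogeneous hydrogenation of the trisubstituted side-chain butenolide from the face opposite the C18 pyrrolidinyl group should place the C20 methyl cis to C18 (20S), while the tetrasubstituted aminal-bearing butenolide is not reduced at 1 atm and protonation of N4 by AcOH suppresses hydrogenolysis of the C5–O bond.

Compound list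
1 | N-Boc-L-glutamic acid 1-benzyl ester | O=C(OCc1ccccc1)[C@@H](NC(=O)OC(C)(C)C)CCC(=O)O | starting material
2 | benzyl (2S)-2-[(tert-butoxycarbonyl)amino]-5-hydroxypentanoate | O=C(OCc1ccccc1)[C@@H](NC(=O)OC(C)(C)C)CCCO | intermediate
3 | benzyl (2S)-2-[(tert-butoxycarbonyl)amino]-5-[(tert-butyldiphenylsilyl)oxy]pentanoate | O=C(OCc1ccccc1)[C@@H](NC(=O)OC(C)(C)C)CCCO[Si](c1ccccc1)(c1ccccc1)C(C)(C)C | intermediate
4 | tert-butyl N-[(2S)-5-[(tert-butyldiphenylsilyl)oxy]-1-[methoxy(methyl)amino]-1-oxopentan-2-yl]carbamate | CON(C)C(=O)[C@@H](NC(=O)OC(C)(C)C)CCCO[Si](c1ccccc1)(c1ccccc1)C(C)(C)C | intermediate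
5 | vinylmagnesium bromide | C=C[Mg]Br | starting material
6 | tert-butyl N-[(4S)-7-[(tert-butyldiphenylsilyl)oxy]-3-oxohept-1-en-4-yl]carbamate | C=CC(=O)[C@@H](NC(=O)OC(C)(C)C)CCCO[Si](c1ccccc1)(c1ccccc1)C(C)(C)C | intermediate
7 | (2S)-3-bromo-2-methylpropan-1-ol | BrC[C@@H](C)CO | starting material
8 | [(2S)-3-bromo-2-methylpropoxy](tert-butyl)dimethylsilane | BrC[C@@H](C)CO[Si](C)(C)C(C)(C)C | intermediate
9 | [(2S)-3-[(tert-butyldimethylsilyl)oxy]-2-methylpropyl]magnesium bromide | Br[Mg]C[C@@H](C)CO[Si](C)(C)C(C)(C)C | intermediate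
10 | tert-butyl N-[(4S,5R,7R)-8-[(tert-butyldimethylsilyl)oxy]-1-[(tert-butyldiphenylsilyl)oxy]-5-ethenyl-5-hydroxy-7-methyloctan-4-yl]carbamate | C=C[C@](O)(C[C@@H](C)CO[Si](C)(C)C(C)(C)C)[C@@H](NC(=O)OC(C)(C)C)CCCO[Si](c1ccccc1)(c1ccccc1)C(C)(C)C | intermediate
11 | tert-butyl N-[(4S,5R,7R)-1-[(tert-butyldiphenylsilyl)oxy]-5-ethenyl-5,8-dihydroxy-7-methyloctan-4-yl]carbamate | C=C[C@](O)(C[C@@H](C)CO)[C@@H](NC(=O)OC(C)(C)C)CCCO[Si](c1ccccc1)(c1ccccc1)C(C)(C)C | intermediate
12 | tert-butyl N-[(1S)-4-[(tert-butyldiphenylsilyl)oxy]-1-[(2R,4R)-2-ethenyl-5-hydroxy-4-methyloxolan-2-yl]butyl]carbamate (lactol, both anomers) | C=C[C@]1(C[C@@H](C)C(O)O1)[C@@H](NC(=O)OC(C)(C)C)CCCO[Si](c2ccccc2)(c2ccccc2)C(C)(C)C | intermediate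
13 | tert-butyl N-[(1S)-4-[(tert-butyldiphenylsilyl)oxy]-1-[(2R,4R)-2-ethenyl-4-methyl-5-oxooxolan-2-yl]butyl]carbamate | C=C[C@]1(C[C@@H](C)C(=O)O1)[C@@H](NC(=O)OC(C)(C)C)CCCO[Si](c2ccccc2)(c2ccccc2)C(C)(C)C | intermediate
14 | 3-methyltetronic acid [4-hydroxy-3-methylfuran-2(5H)-one] | CC1=C(O)COC1=O | starting material
15 | 4-methyl-5-oxo-2,5-dihydrofuran-3-yl trifluoromethanesulfonate | CC1=C(OS(=O)(=O)C(F)(F)F)COC1=O | intermediate
16 | tert-butyl N-[(1S)-1-[(2S,4R)-2-[2-(9-borabicyclo[3.3.1]nonan-9-yl)ethyl]-4-methyl-5-oxooxolan-2-yl]-4-[(tert-butyldiphenylsilyl)oxy]butyl]carbamate | C1CCC2CCCC1B2CC[C@]1(C[C@@H](C)C(=O)O1)[C@@H](NC(=O)OC(C)(C)C)CCCO[Si](c2ccccc2)(c2ccccc2)C(C)(C)C | intermediate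
17 | tert-butyl N-[(1S)-4-[(tert-butyldiphenylsilyl)oxy]-1-[(2S,4R)-4-methyl-2-[2-(4-methyl-5-oxo-2,5-dihydrofuran-3-yl)ethyl]-5-oxooxolan-2-yl]butyl]carbamate | CC1=C(CC[C@]2(C[C@@H](C)C(=O)O2)[C@@H](NC(=O)OC(C)(C)C)CCCO[Si](c3ccccc3)(c3ccccc3)C(C)(C)C)COC1=O | intermediate
18 | tert-butyl N-[(1S)-4-[(tert-butyldiphenylsilyl)oxy]-1-[(2S,4R)-4-methyl-2-[2-[4-methyl-5-(triisopropylsilyloxy)furan-3-yl]ethyl]-5-oxooxolan-2-yl]butyl]carbamate | Cc1c(CC[C@]2(C[C@@H](C)C(=O)O2)[C@@H](NC(=O)OC(C)(C)C)CCCO[Si](c3ccccc3)(c3ccccc3)C(C)(C)C)coc1O[Si](C(C)C)(C(C)C)C(C)C | intermediate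
19 | tert-butyl N-[(1S)-4-[(tert-butyldiphenylsilyl)oxy]-1-[(2S,4R)-2-[2-(2-hydroxy-4-methyl-5-oxo-2,5-dihydrofuran-3-yl)ethyl]-4-methyl-5-oxooxolan-2-yl]butyl]carbamate (lactol carbon both epimers) | CC1=C(CC[C@]2(C[C@@H](C)C(=O)O2)[C@@H](NC(=O)OC(C)(C)C)CCCO[Si](c3ccccc3)(c3ccccc3)C(C)(C)C)C(O)OC1=O | intermediate
20 | N4-Boc tricyclic aminal: 3-methylbutenolide fused at C5–C6 to the azepane through the N4–C5–O aminal; (9S,11R) spiro α-methyl-γ-lactone at C9; (9aS) 3-[(tert-butyldiphenylsilyl)oxy]propyl at C9a; C5 both epimers | CC1=C2CC[C@]3(C[C@@H](C)C(=O)O3)[C@H](CCCO[Si](c4ccccc4)(c4ccccc4)C(C)(C)C)N(C(=O)OC(C)(C)C)C2OC1=O | intermediate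
21 | N4-Boc tricyclic aminal alcohol: as 20 with a (9aS) 3-hydroxypropyl chain; C5 both epimers | CC1=C2CC[C@]3(C[C@@H](C)C(=O)O3)[C@H](CCCO)N(C(=O)OC(C)(C)C)C2OC1=O | intermediate
22 | N4-Boc tricyclic aminal aldehyde: as 20 with a (9aS) 3-oxopropyl chain (C3 = CHO); C5 both epimers | CC1=C2CC[C@]3(C[C@@H](C)C(=O)O3)[C@H](CCC=O)N(C(=O)OC(C)(C)C)C2OC1=O | intermediate
23 | 3-methylfuran-2(5H)-one | CC1=CCOC1=O | starting material
24 | triisopropyl[(3-methylfuran-2-yl)oxy]silane | Cc1ccoc1O[Si](C(C)C)(C(C)C)C(C)C | intermediate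
25 | N4-H tricyclic aminal aldehyde as its ammonium trifluoroacetate (22 without Boc); C5 both epimers | CC1=C2CC[C@]3(C[C@@H](C)C(=O)O3)[C@H](CCC=O)[NH2+]C2OC1=O.[O-]C(=O)C(F)(F)F | intermediate
26 | tetracyclic pyrrolinium trifluoroacetate (N4=C3 iminium; 9S,9aS,11R; C5 both epimers) | CC1=C2CC[C@]3(C[C@@H](C)C(=O)O3)[C@@H]3CCC=[N+]3C2OC1=O.[O-]C(=O)C(F)(F)F | intermediate
27 | 19,20-didehydro target: C3 bears the (18S) 4-methyl-5-oxo-2,5-dihydrofuran-2-yl group; (3S,5S,9S,9aS,11R,18S) | CC1=C2CC[C@]3(C[C@@H](C)C(=O)O3)[C@@H]3CC[C@@H]([C@@H]4C=C(C)C(=O)O4)N3[C@H]2OC1=O | intermediate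
28 | CNP0155196.1 (3S,5S,9S,9aS,11R,18S,20S) | CC1=C2CC[C@]3(C[C@@H](C)C(=O)O3)[C@@H]3CC[C@@H]([C@@H]4C[C@H](C)C(=O)O4)N3[C@H]2OC1=O | target

Total step count: 17. Longest linear sequence: 14 steps (steps 1–4, 6–8, 10–14, 16 and 17); steps 5, 9 and 15 make the three side fragments.

Steps most likely to fail

Risk 1, step 16 (key step). What may go wrong: premature ionisation of the C5 acyloxy-aminal, so that the silyloxyfuran or the enol of the aldehyde attacks C5 instead of C3, and erosion of the threo preference in the Mannich addition. The fallback closes the same ring by N-alkylation instead of iminium chemistry; it sets out from 22 and returns at 28. Aldehyde 22 and 24 are combined in a fluoride-catalysed vinylogous aldol addition (Bu4NF cat., THF, −78 °C), which is expected to favour the erythro hydroxy butenolide F1 (3R,18S). The remote C9a centre does not control the absolute sense, so the unwanted erythro isomer has to be separated or a Ti(Oi-Pr)4/BINOL-catalysed variant used. Hydrogenation (H2, Rh/Al2O3, EtOAc) from the face opposite C3 should give the cis-lactone alcohol F2, and MsCl, Et3N, CH2Cl2, 0 °C gives the mesylate F3. CF3CO2H then removes the Boc group and, after neutralisation with K2CO3 in MeCN at 50 °C, N4 should displace the mesylate in a 5-exo-tet SN2 reaction with inversion at C3. This gives 28 directly, with the pyrrolidine again the last ring closed.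

Risk 2, step 12. What may go wrong: the weakly nucleophilic carbamate nitrogen fails to close the seven-membered N-acyl-N,O-acetal before acid-promoted loss of the Boc group or intermolecular acetal formation sets in. The fallback uses amine condensation followed by re-acylation; it sets out from 19 and returns at 20. CF3CO2H in CH2Cl2 removes the Boc group; on neutralisation (aq. NaHCO3, CH2Cl2, 0 °C) the primary amine F4 should condense with the ring-opened formyl acid form of the pseudo-acid to give the cyclic N–H aminal F5, in equilibrium with the conjugated imino acid. F5 is capped in the same flask with Boc2O to give 20. O-to-N acyl transfer onto the neighbouring lactone is not expected to compete, because it would need a strained bicyclo[2.2.1] tetrahedral intermediate.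

Risk 3, step 6. What may go wrong: conjugate addition of the Grignard reagent to the vinyl ketone and incomplete chelation control, which would lower the diastereoselectivity at C9. The fallback masks the enone; it sets out from 6 and returns at 10. PhSeH (from (PhSe)2 and NaBH4, EtOH, 0 °C) adds to the enone to give the β-phenylselanyl ketone F6, a saturated ketone. Chelation-controlled 1,2-addition of 9 (THF, −78 °C) should then give the carbinol F7 without a competing conjugate pathway. Oxidation (H2O2, pyridine, CH2Cl2, 0 °C → rt) and syn-elimination of the selenoxide regenerate the vinyl group and give 10.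

Further compounds
F1 | step 16 | erythro hydroxy butenolide: N4-Boc tricycle of 22 whose C9a chain is CH2CH2–CH(OH)–(4-methyl-5-oxo-2,5-dihydrofuran-2-yl), (3R,18S), C5 both epimers | CC1=C2CC[C@]3(C[C@@H](C)C(=O)O3)[C@H](CC[C@@H](O)[C@@H]4C=C(C)C(=O)O4)N(C(=O)OC(C)(C)C)C2OC1=O
F2 | step 16 | cis-lactone alcohol: F1 with the saturated (18S,20S) α-methyl-γ-lactone, (3R) carbinol | CC1=C2CC[C@]3(C[C@@H](C)C(=O)O3)[C@H](CC[C@@H](O)[C@@H]4C[C@H](C)C(=O)O4)N(C(=O)OC(C)(C)C)C2OC1=O
F3 | step 16 | methanesulfonate of F2 at the (3R) carbinol | CC1=C2CC[C@]3(C[C@@H](C)C(=O)O3)[C@H](CC[C@@H](OS(C)(=O)=O)[C@@H]4C[C@H](C)C(=O)O4)N(C(=O)OC(C)(C)C)C2OC1=O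
F4 | step 12 | primary amine: 19 without the Boc group | CC1=C(CC[C@]2(C[C@@H](C)C(=O)O2)[C@@H](N)CCCO[Si](c3ccccc3)(c3ccccc3)C(C)(C)C)C(O)OC1=O
F5 | step 12 | cyclic N4–H aminal: 20 without the Boc group, C5 both epimers | CC1=C2CC[C@]3(C[C@@H](C)C(=O)O3)[C@H](CCCO[Si](c4ccccc4)(c4ccccc4)C(C)(C)C)NC2OC1=O
F6 | step 6 | tert-butyl N-[(4S)-7-[(tert-butyldiphenylsilyl)oxy]-3-oxo-1-(phenylselanyl)heptan-4-yl]carbamate | O=C(CC[Se]c1ccccc1)[C@@H](NC(=O)OC(C)(C)C)CCCO[Si](c1ccccc1)(c1ccccc1)C(C)(C)C
F7 | step 6 | tert-butyl N-[(4S,5R,7R)-8-[(tert-butyldimethylsilyl)oxy]-1-[(tert-butyldiphenylsilyl)oxy]-5-hydroxy-7-methyl-5-[2-(phenylselanyl)ethyl]octan-4-yl]carbamate | c1ccccc1[Se]CC[C@](O)(C[C@@H](C)CO[Si](C)(C)C(C)(C)C)[C@@H](NC(=O)OC(C)(C)C)CCCO[Si](c1ccccc1)(c1ccccc1)C(C)(C)C
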